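## Retrosynthetic overview

1. Carbocycle (first ring made): acetylacetone 1 and prenyl bromide 2 give gem-diprenyl diketone 3. After C-acetylation to triketone 4, the ring C=C bond is closed by a polyketide-type (Collie) aldol condensation, via ketol 5, to vinylogous acid 6, so the diprenylated carbon is fixed before the ring exists.
2. Arene (bought): 3-methoxybenzonitrile 7; the future C3 comes from ortho-formylation to cyanoaldehyde 8.
3. Lactam ring (second ring made, in the last flask): 8 is converted in situ into the hydroxylactam-type methoxy lactam 9, the precursor of N-acyl imine 10.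
4. Last bond, C3–C(dienone): enantioselective Mannich addition of 6 to 10 under a chiral phosphoric acid gives target 11 and its only stereocentre (R).

Assumption: the single stereocentre is (R) (CIP order N > dienone C > aryl C > H) and this vinylogous Mannich base is taken to be configurationally stable at or below room temperature without strong acid or base; the enantiomer of the phosphoric acid that gives Si-face attack is fixed from the measured sense of induction, and the route is written for it.

## Route

Step 1
Reactants: 1 pentane-2,4-dione (acetylacetone); 2 1-bromo-3-methylbut-2-ene (prenyl bromide, 2.3 equiv)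
Product: 3 3,3-bis(3-methylbut-2-en-1-yl)pentane-2,4-dione
Conditions: K2CO3 (3 equiv), acetone, 56 °C, 24 h
Reagents that add atoms: none
Why: double enolate C-alkylation of a 1,3-diketone with a soft allylic bromide builds the quaternary gem-diprenyl carbon on an acyclic precursor, which avoids the site-selectivity problem of prenylating orcinol itself; no stereocentre is formed.

Step 2
Reactants: 3 3,3-bis(3-methylbut-2-en-1-yl)pentane-2,4-dione
Product: 6 3-hydroxy-5-methyl-6,6-bis(3-methylbut-2-en-1-yl)cyclohexa-2,4-dien-1-one, via triketone 4 (not isolated), via ketol 5 (not isolated)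
Conditions: MgBr2·OEt2 (2.5 equiv), i-Pr2NEt (3 equiv), 1-acetyl-1H-benzotriazole (1.05 equiv), CH2Cl2, 23 °C; evaporate; then 2 M aq NaOH, MeOH, 23 °C; aq HCl to pH 3, 0 °C
Reagents that add atoms: 1-acetyl-1H-benzotriazole, CC(=O)n1nnc2ccccc12
Why: soft-enolisation Claisen-type C-acylation of one acetyl methyl gives β-triketone 4, whose diketonate in aqueous base undergoes a Collie-type intramolecular aldol addition of its terminal methyl onto the only non-enolised ketone and E1cB dehydration (the aldol logic that makes the orcinol ring in nature); the quaternary carbon blocks aromatisation, so the ring stops at vinylogous acid 6, and the stereocentre of racemic ketol 5 is lost on dehydration.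

Step 3
Reactants: 7 3-methoxybenzonitrile
Product: 8 2-formyl-3-methoxybenzonitrile
Conditions: lithium 2,2,6,6-tetramethylpiperidide (1.15 equiv, made in the flask from 2,2,6,6-tetramethylpiperidine and n-BuLi), THF, −78 °C, 20 min; DMF (2 equiv), −78 °C; 2 M aq HCl, −78 → 0 °C
Reagents that add atoms: N,N-dimethylformamide, CN(C)C=O
Why: directed ortho-metalation by a non-nucleophilic lithium amide at the C–H flanked by the nitrile and the methoxy group, then formylation with DMF; the cold acidic quench releases the aldehyde before the amino alkoxide can cyclise onto the nitrile, and no stereocentre is formed.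

Step 4
Reactants: 8 2-formyl-3-methoxybenzonitrile; 6 3-hydroxy-5-methyl-6,6-bis(3-methylbut-2-en-1-yl)cyclohexa-2,4-dien-1-one (1.1 equiv)
Product: 11 (3R)-3-[2-hydroxy-4-methyl-5,5-bis(3-methylbut-2-en-1-yl)-6-oxocyclohexa-1,3-dien-1-yl]-4-methoxy-2,3-dihydro-1H-isoindol-1-one, via methoxy lactam 9 (not isolated), via acyl imine 10 (not isolated)
Conditions: Et3N (0.3 equiv), MeOH, 40 °C, 2 h; evaporate, toluene azeotrope; then 6, enantiopure 3,3′-bis(2,4,6-triisopropylphenyl)-1,1′-binaphthyl-2,2′-diyl hydrogen phosphate (10 mol %, of the series that gives 11), 5 Å molecular sieves, toluene, −20 °C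
Reagents that add atoms: none
Why: Proposed new method: Et3N-catalysed addition of methanol to the aldehyde, attack of the hemiacetal alkoxide on the nitrile and imidate-to-lactam rearrangement close the lactam ring as the hydroxylactam-type N,O-acetal 9 (the known tandem behaviour of 2-cyanobenzaldehydes in alcohols), after which the chiral phosphoric acid expels methanol to give the ion-paired N-acyliminium form of 10 (helped by the ortho-methoxy group) and, hydrogen-bonding the enol O–H of 6 through P=O, delivers C2 of 6 to the Si face of C3 (N > aryl C > H) so that C3 becomes (R), the closest known reaction type being chiral-phosphoric-acid-catalysed Mannich and aza-Friedel–Crafts additions of 1,3-dicarbonyl enols and indoles to N-acyl imines generated from 3-hydroxyisoindolinones.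

## Compound list

1 | pentane-2,4-dione (acetylacetone) | CC(=O)CC(C)=O | starting material
2 | 1-bromo-3-methylbut-2-ene (prenyl bromide) | CC(C)=CCBr | starting material
3 | 3,3-bis(3-methylbut-2-en-1-yl)pentane-2,4-dione | CC(=O)C(CC=C(C)C)(CC=C(C)C)C(C)=O | intermediate
4 | 3,3-bis(3-methylbut-2-en-1-yl)heptane-2,4,6-trione (not isolated) | CC(=O)CC(=O)C(CC=C(C)C)(CC=C(C)C)C(C)=O | intermediate
5 | racemic 5-hydroxy-5-methyl-4,4-bis(3-methylbut-2-en-1-yl)cyclohexane-1,3-dione (not isolated) | CC1(O)CC(=O)CC(=O)C1(CC=C(C)C)CC=C(C)C | intermediate
6 | 3-hydroxy-5-methyl-6,6-bis(3-methylbut-2-en-1-yl)cyclohexa-2,4-dien-1-one (vinylogous acid) | CC1=CC(O)=CC(=O)C1(CC=C(C)C)CC=C(C)C | intermediate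
7 | 3-methoxybenzonitrile | COc1cccc(C#N)c1 | starting material
8 | 2-formyl-3-methoxybenzonitrile | COc1cccc(C#N)c1C=O | intermediate
9 | racemic 3,4-dimethoxy-2,3-dihydro-1H-isoindol-1-one (not isolated) | COC1NC(=O)c2cccc(OC)c12 | intermediate
10 | 4-methoxy-1H-isoindol-1-one, the N-acyl imine, present as its phosphate-bound N-acyliminium (not isolated) | COc1cccc2c1C=NC2=O | intermediate
11 | (3R)-3-[2-hydroxy-4-methyl-5,5-bis(3-methylbut-2-en-1-yl)-6-oxocyclohexa-1,3-dien-1-yl]-4-methoxy-2,3-dihydro-1H-isoindol-1-one | COc1cccc2c1[C@H](C1=C(O)C=C(C)C(CC=C(C)C)(CC=C(C)C)C1=O)NC2=O | target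

## Step count and risks

Total steps: 4. Longest linear sequence: 3 (steps 1, 2, 4); the arene branch is 2 (steps 3, 4).

Steps most likely to fail, most risky first:

**Step 2 (acetylation and aldol ring closure).** Risks are double acylation, hydroxide retro-Claisen cleavage of the 2,2-disubstituted diketone unit, and retro-aldol opening of ketol 5 toward an isomeric triketone that would aromatise. The fallback sets out from 3 and comes back at 6, replacing acylation/aldol by a Michael–Claisen annulation. Methanolysis of 3 (NaOMe, MeOH, 23 °C; retro-Claisen loss of one acetyl) gives 6-methyl-3-(3-methylbut-2-en-1-yl)hept-5-en-2-one F1. Its more substituted potassium enolate (KOt-Bu, t-BuOH/THF, 0 → 23 °C) adds in Michael fashion to methyl but-2-ynoate to give methyl (2Z)-4-acetyl-3,7-dimethyl-4-(3-methylbut-2-en-1-yl)octa-2,6-dienoate F2. F2 is not isolated: its E isomer equilibrates under the base, and the methyl-ketone enolate closes onto the ester by Claisen condensation, giving 6 directly.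

**Step 4 (lactam formation and asymmetric Mannich addition).** Risks are racemic background catalysis by the acidic vinylogous acid 6 and erosion of ee by retro-Mannich. The fallback sets out from 6 and 8 and comes back at 11, replacing catalyst control by resolution with recycling. Stage one is run as before; an achiral acid (diphenyl phosphate, 10 mol %, toluene, 23 °C) then gives racemic 3-[2-hydroxy-4-methyl-5,5-bis(3-methylbut-2-en-1-yl)-6-oxocyclohexa-1,3-dien-1-yl]-4-methoxy-2,3-dihydro-1H-isoindol-1-one F4. Preparative chiral SFC on an amylose tris(3,5-dimethylphenylcarbamate) phase separates 11 from (3S)-3-[2-hydroxy-4-methyl-5,5-bis(3-methylbut-2-en-1-yl)-6-oxocyclohexa-1,3-dien-1-yl]-4-methoxy-2,3-dihydro-1H-isoindol-1-one F5. F5 is re-racemised with the same acid at 60 °C (retro-Mannich and re-addition through 10 and 6) and resubmitted.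

**Step 3 (ortho-formylation of the nitrile).** Risks are addition of the aryllithium to the nitrile of unreacted 7 and cyclisation of the DMF adduct onto the nitrile. The fallback sets out from 7 and comes back at 8, replacing direct lithiation–formylation by halogenation and halogen–metal exchange. Deprotonative zincation under in situ trapping (lithium 2,2,6,6-tetramethylpiperidide with ZnCl2·TMEDA, TMEDA being N,N,N′,N′-tetramethylethylenediamine, THF, 0 °C) followed by I2 gives 2-iodo-3-methoxybenzonitrile F3. Iodine–magnesium exchange (i-PrMgCl·LiCl, THF, −40 °C), DMF and a cold aqueous acid quench then give 8 through a less basic arylmagnesium and a less nucleophilic magnesium alkoxide.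

## Further compounds

F1 | step 2 | 6-methyl-3-(3-methylbut-2-en-1-yl)hept-5-en-2-one | CC(=O)C(CC=C(C)C)CC=C(C)C
F2 | step 2 | methyl (2Z)-4-acetyl-3,7-dimethyl-4-(3-methylbut-2-en-1-yl)octa-2,6-dienoate | COC(=O)/C=C(/C)C(CC=C(C)C)(CC=C(C)C)C(C)=O
F3 | step 3 | 2-iodo-3-methoxybenzonitrile | COc1cccc(C#N)c1I
F4 | step 4 | racemic 3-[2-hydroxy-4-methyl-5,5-bis(3-methylbut-2-en-1-yl)-6-oxocyclohexa-1,3-dien-1-yl]-4-methoxy-2,3-dihydro-1H-isoindol-1-one | COc1cccc2c1C(C1=C(O)C=C(C)C(CC=C(C)C)(CC=C(C)C)C1=O)NC2=O
F5 | step 4 | (3S)-3-[2-hydroxy-4-methyl-5,5-bis(3-methylbut-2-en-1-yl)-6-oxocyclohexa-1,3-dien-1-yl]-4-methoxy-2,3-dihydro-1H-isoindol-1-one | COc1cccc2c1[C@@H](C1=C(O)C=C(C)C(CC=C(C)C)(CC=C(C)C)C1=O)NC2=O
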